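The runs are simulated with made-up constants, and the scatter is random.

At late times both earlier runs are still moving, though by 8.00 h intermediate A has come down to 2.4% on Tuesday's and 2.2% on Wednesday's. Side product A, at 45.7% and 56.8%, is still climbing and leads Tuesday's and Wednesday's.

| setting | Tuesday's | Wednesday's | dawn | dusk |
|---|---|---|---|---|
| starting material | 34 mM | 34 mM | 34 mM | 34 mM |
| reagent | 26 mM | 46 mM | 36.0 mM | 54.0 mM |
| remark | run made earlier | run made earlier |  |  |
| time |  |  | 10 h | 10 h |

| run | time / h | starting material / % | side product A / % | target / % | intermediate A / % |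
|---|---|---|---|---|---|
| Tuesday's | 0.833 | 67.6 | 8.5 | 3.4 | 16.3 |
| Tuesday's | 2.50 | 54.4 | 25.4 | 6.6 | 9.4 |
| Tuesday's | 5.00 | 45.8 | 38.2 | 8.2 | 5.4 |
| Tuesday's | 8.00 | 40.2 | 45.7 | 8.5 | 2.4 |
| Wednesday's | 2.00 | 36.2 | 29.3 | 15.3 | 13.9 |
| Wednesday's | 4.00 | 24.3 | 44.2 | 20.4 | 6.6 |
| Wednesday's | 5.00 | 21.8 | 49.3 | 22.8 | 5.0 |
| Wednesday's | 8.00 | 13.7 | 56.8 | 23.3 | 2.2 |

(readings scatter by 0.5 percentage points)

- in percentages every species weighs as the starting material in it: one side product B counts as two
- for target the crystals are counted in
- as a solid, counted per litre of solution: crystals
- the numbers in the tables scatter by 0.5 percentage points (one standard deviation)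
- reactions considered so far: starting material + reagent <-> intermediate A; intermediate A -> side product A; reagent + intermediate A -> target; intermediate A <-> intermediate B; reagent + intermediate B <-> intermediate C; crystals <-> target; starting material + intermediate C -> side product B
- a reading of intermediate A is of its free form alone

- which of these there is most of at the end, counted by the starting material in it, dawn (starting material / target / intermediate A / side product A)
- which of these there is most of at the end, counted by the starting material in it, dusk (starting material / target / intermediate A / side product A)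
- the largest of these amounts at the end, in percent of the starting material charged, dawn
- the largest of these amounts at the end, in percent of the starting material charged, dusk

We read the runs as a ladder. On the fastest rung, starting material and reagent bind: at Tuesday's first reading, 0.833 h, intermediate A already stands at 16.3%, higher than at 2.50 h.

On the middle rung we freeze one number, the clock κ, the side product A made per hour per unit of intermediate A. With Y for side product A and X for intermediate A, Wednesday's readings from 2.00 h to 8.00 h give

κ = ΔY / ∫X dt = 0.741 h⁻¹, so 1/κ = 1.35 h.

Tuesday's readings give 0.672 h⁻¹.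

On the slowest rung, Wednesday's starting material falls by a factor e in 6.46 h, longer than 1/κ, so late on we hold X at its last reading.

Dawn's reagent is the midpoint of the two runs, 36.0 mM, and Wednesday's is the nearest run to dusk. Adding κX over the last 2.00 h:

dawn: Y ≈ 54.7%
dusk: Y ≈ 60.1%

The forecast names side product A for dawn and side product A for dusk, at 54% and 60%, holding that “the reagent largely sets the outcome”.

The flasks give side product A at 57.8% for dawn and side product A at 60.1% for dusk, so the forecast held.

    starting material + reagent ⇌ intermediate A (K = 34.0 M⁻¹, k = 0.550 M⁻¹ min⁻¹)
    intermediate A → side product A (k = 0.0130 min⁻¹)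
    reagent + intermediate A → target (k = 0.270 M⁻¹ min⁻¹)
    intermediate A ⇌ intermediate B (K = 0.320, k = 0.0140 min⁻¹)
    reagent + intermediate B ⇌ intermediate C (K = 34.0 M⁻¹, k = 0.0450 M⁻¹ min⁻¹)
    crystals ⇌ target, rate k6*(cs6 - [target]) while solid is left; crystals form when [target] > cs6 (solubility = 9.60 mM, k = 0.260 min⁻¹)
    starting material + intermediate C → side product B (k = 0.0270 M⁻¹ min⁻¹)

Dawn still holds 22.7% starting material at 10.0 h. From 5.00 h to 10.0 h, κ times the mean intermediate A gives dawn 13 percentage points; it gained 12 points. A second pair, charged as dawn, was stopped at 2.5 h and 4.0 h with intermediate A at 11.2% and 6.93%. κ gives a gain of 10 points between them; side product A went from 30.4% to 40.7%.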